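In the 6.0 min of a run the substrate becomes an intermediate, and what you want to know is how that intermediate is shared out among its partners.

- Monday's: substrate 0.050 M; second nucleophile 2.80 equiv; solid first nucleophile 0.600 equiv; time 6.0 min
- Saturday's: substrate 0.050 M; second nucleophile 1.10 equiv; solid first nucleophile 0.600 equiv; time 6.0 min

    first nucleophile + target → over-reaction product (k1 = 0.370 M⁻¹ s⁻¹)
    second nucleophile + intermediate → other capture product (k2 = 36.9 M⁻¹ s⁻¹)
    substrate → intermediate (k3 = 0.369 s⁻¹)
    first nucleophile + intermediate → target (k4 = 25.8 M⁻¹ s⁻¹)
    intermediate → solvolysis product (k5 = 3.80 s⁻¹)
    solid first nucleophile ⇌ first nucleophile, rate k6*(cs6 - [first nucleophile]) while solid is left; crystals form when [first nucleophile] > cs6 (cs6 = 15 mM, k6 = 0.200 s⁻¹)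

1. which of these there is most of at the end, counted by the substrate in it, Monday's (over-reaction product / solvolysis product / target / other capture product)
2. which of these there is most of at the end, counted by the substrate in it, Saturday's (over-reaction product / solvolysis product / target / other capture product)
3. final amount of the leader among these, as a percentage of the substrate charged, in Monday's
4. final amount of the leader among these, as a percentage of the substrate charged, in Saturday's

- as a solid, counted per litre of solution: solid first nucleophile
- at the start none of the solid first nucleophile is in solution
- run time (Monday's): 6.0 min

**Fastest rung.** At Monday's charged loading, solvolysis and second-nucleophile capture together give the intermediate a mean life of 0.112 s. On Saturday's the same sum gives 0.172 s. The substrate's mean life is 2.71 s, which is longer than either, so the intermediate is passed on about as fast as it forms.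

**Middle rung.** The first nucleophile climbs towards its solubility with a time constant of 5.00 s, longer than the substrate's mean life. Even at its solubility, 15 mM, the first nucleophile captures at 0.387 s⁻¹, while solvolysis runs ten times as fast. So I set this route aside in my reckoning.

**Slowest rung.** At that solubility the target has a mean life of about 3.00 min, far longer than the substrate's, so it thins out within the run.

**Fraction left.** Capture and solvolysis draw on the same intermediate, so work with f, the fraction of second nucleophile left. Capture product is the charged equivalents times the fraction spent. Solvolysis product, as a fraction of the substrate charged, is −κ ln f, where κ is the balance loading: the equivalents of second nucleophile at which the two routes run equally at a given substrate concentration, the selectivity factor written as a loading. Here κ is 2.06 equiv.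

**My reckoning.** Monday's mean loading, taken as the charge less half of what the starting split spends, is about 2.51 equiv, which gives capture 54.9 % and leaves f near 0.804. Solvolysis is then 45.0 %, so capture leads. Saturday's mean loading of 0.926 equiv gives capture 31.0 %, f near 0.718, and solvolysis 68.2 %, which leads.

**The forecast.** It names other capture product at 54 % for Monday's and solvolysis product at 66.5 % for Saturday's, on the ground that “the second nucleophile's loading decides the leader, allowing for its depletion during the run”. Its leaders are the same as mine, but its Saturday figure stands lower than mine.

**The outcome.** Monday's ends with other capture product at 54.1 %, Saturday's with solvolysis product at 67.0 %. With 81 % of Monday's second nucleophile left, −κ ln f gives 44.2 % against the 44.2 % of solvolysis product found. Now take a neighbour like Monday's but with 0.12 M of substrate, the equivalents held. Its κ falls to 0.858 equiv, and with 74 % of its second nucleophile left, −κ ln f gives 25.8 %. That flask ends with 26.0 % of solvolysis product.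

The constants are those of an exercise; what happens was integrated by code.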